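**Plan**
1. Cuts: (a) the benzylic CH2–CH bond and the aryl O–C(ketal) bond of the pyran ring, giving an o-quinone methide and a dihydrofuran; (b) the two ring A bonds that join the carbons bearing the lactone C=O and the (CH2)7 chain to their neighbours C–OMe and C–CH2, giving a macrocyclic ynoate and an oxygenated diene; (c) the lactone C(=O)–O bond, the alkyne–CO2H bond and the CH2–CH2 bond beside the carbinol.
2. Forward order: the chain is assembled, ring B (the 12-membered lactone) is closed by macrolactonisation, ring A is annulated onto it by [4+2] and aromatisation, and the pyran ring with its cis-fused ketal is closed last by hetero-[4+2] onto the preformed five-membered ring of the dihydrofuran.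
3. Enabling feature: the two adjacent ring A carbons that carry C(=O)O and the heptamethylene chain belong to both ring A and ring B; written as C≡C they are the α- and β-carbons of a 2-ynoate inside ring B, and the other four ring A carbons (C–OMe, C–H, C–O, C–CH2) form an oxygenated buta-1,3-diene.
4. Stereochemistry: the lactone carbinol (R) comes from (R)-propylene oxide and is never broken; the C-methyl centre of the tetrahydrofuran ring (S) comes from an Evans alkylation; the ring-fusion CH and the ketal carbon come from suprafacial cycloaddition on the face of the dihydrofuran anti to that methyl group.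

Key step: step 8

Remark: the target SMILES places the C-methyl group of the tetrahydrofuran ring trans to the benzylic CH2 and cis to the ketal methyl, which is what addition to the less hindered face of (S)-26 delivers; 10, 20 and 21 are taken as purchasable.

**Route**

Step 1
Reactants: 1 oct-1-yne; 2 (R)-2-methyloxirane ((R)-propylene oxide)
Product: 4 (R)-undec-4-yn-2-ol, via lithium oct-1-yn-1-ide 3 (not isolated)
Conditions: n-BuLi, THF, −78 °C; BF3·OEt2, then 2, −78 °C; sat. aq NH4Cl
Reagents that add atoms: none
Why: BF3-assisted alkynylation of a terminal epoxide by a lithium acetylide is an SN2 attack at the unsubstituted CH2, so the stereocentre of 2 is not touched and appears in 4 as (R).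

Step 2
Reactants: 4 (R)-undec-4-yn-2-ol
Product: 5 (R)-undec-10-yn-2-ol
Conditions: KH, H2N(CH2)3NH2, rt; then 4, 0 °C to rt; H2O
Reagents that add atoms: none
Why: Alkyne zipper isomerisation, in which the potassium amide of 1,3-diaminopropane moves the triple bond through allene intermediates along the unbranched chain until it is trapped as the terminal acetylide, while the carbinol carbon, held as its alkoxide, is not deprotonated and keeps its configuration.

Step 3
Reactants: 5 (R)-undec-10-yn-2-ol
Product: 7 (R)-11-hydroxydodec-2-ynoic acid, via dilithium alkoxide acetylide 6 (not isolated)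
Conditions: n-BuLi (2.2 equiv), THF, −78 to −20 °C; CO2, −78 °C to rt; 1 M HCl
Reagents that add atoms: carbon dioxide, O=C=O
Why: Carboxylation of a lithium acetylide, in which double deprotonation gives 6, its carbon nucleophile takes up CO2, and acidification returns the free alcohol from any alkyl carbonate formed at oxygen.

Step 4
Reactants: 7 (R)-11-hydroxydodec-2-ynoic acid
Product: 9 (R)-12-methyloxacyclododec-3-yn-2-one, via mixed trichlorobenzoic anhydride 8 (not isolated)
Conditions: 2,4,6-Cl3C6H2COCl, Et3N, THF, rt; then slow addition to DMAP, toluene, 80 °C (about 1 mM)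
Reagents that add atoms: none
Why: Yamaguchi macrolactonisation, in which DMAP transfers the alkynoyl group of 8 to the secondary alcohol under high dilution without breaking the C–O bond of the stereocentre, so (R) is retained, and the linear C–C≡C–C unit fits a 12-membered ring as it does in cyclododecyne.

Step 5
Reactants: 10 3-methoxypropanoyl chloride; 11 1,1-dichloroethene
Product: 13 1,1-dichloro-5-methoxypent-1-en-3-one, via 1,1,1-trichloro-5-methoxypentan-3-one 12 (not isolated)
Conditions: AlCl3, CH2Cl2, 0 °C to rt; ice-water; then Et3N, Et2O, 0 °C to rt
Reagents that add atoms: none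
Why: Friedel–Crafts-type acylation of an alkene (the acylium ion adds to the CH2 terminus of 11 and chloride capture gives 12) followed by E1cB loss of HCl gives the β,β-dichlorovinyl ketone, and any methanol lost from the β-methoxy ketone under the Lewis acid is put back by conjugate addition in step 6.

Step 6
Reactants: 13 1,1-dichloro-5-methoxypent-1-en-3-one
Product: 15 1,1,5-trimethoxypent-1-en-3-one, via 1-chloro-1,5-dimethoxypent-1-en-3-one 14 (not isolated)
Conditions: NaOMe (2.1 equiv), MeOH, 0 °C to rt
Reagents that add atoms: sodium methoxide, [Na+].[O-]C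
Why: Two successive addition–elimination steps (vinylic nucleophilic substitution) at the β-carbon of the enone replace both chlorides by methoxide, the standard passage from β,β-dichlorovinyl ketones to β-keto ketene acetals.

Step 7
Reactants: 15 1,1,5-trimethoxypent-1-en-3-one
Product: 16 (3Z)-1,1,5-trimethoxy-3-(trimethylsilyloxy)penta-1,3-diene
Conditions: TMSOTf, Et3N, Et2O, 0 °C; pentane extraction, bulb-to-bulb distillation
Reagents that add atoms: trimethylsilyl trifluoromethanesulfonate, C[Si](C)(C)OS(=O)(=O)C(F)(F)F
Why: Soft enolisation (O-silylation of the vinylogous carbonate carbonyl, then α'-deprotonation by Et3N) gives the cross-conjugated 2-silyloxydiene, and the geometry with CH2OMe cis to OSiMe3 is preferred because it avoids allylic strain with the ketene acetal arm.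

Step 8
Reactants: 9 (R)-12-methyloxacyclododec-3-yn-2-one; 16 (3Z)-1,1,5-trimethoxy-3-(trimethylsilyloxy)penta-1,3-diene
Product: 19 methoxymethyl phenol macrolide, via cyclohexa-1,4-diene cycloadduct 17 (not isolated), via aryl trimethylsilyl ether 18 (not isolated)
Conditions: 16 (3 equiv), toluene, sealed tube, 130 °C; then 0.5 M HCl, THF, rt
Reagents that add atoms: none
Why: The electron-rich diene 16 and the electron-poor alkyne of ynolide 9 should combine in a concerted but asynchronous normal-demand [4+2] cycloaddition in which the silyl enol ether terminus C4 of 16 bonds to the ynoate β-carbon and the ketene acetal carbon C1 to the α-carbon, giving cyclohexa-1,4-diene 17. Loss of methanol from the C1 ketal and the C4–H of 17 then aromatises the new ring to silyl ether 18, and dilute acid frees phenol 19. The closest known reaction type is the Diels–Alder benzannulation of alkynoates and of macrocyclic ynolides with 1,1-dialkoxy-3-silyloxy and bis(silyloxy) dienes, which delivers resorcylic esters. Ring A is closed by intermolecular [4+2] annulation across the two alkyne carbons of the intact 12-membered lactone, so both new ring bonds (C1 to Cα and C4 to Cβ) form in one operation and the macrocycle becomes ortho-fused. No new stereocentre survives, because the only sp3 centre created (C4 of 17) is erased on aromatisation and the lactone stereocentre is remote and untouched. The step needs regioselectivity, which the matched polarisation secures (largest HOMO coefficient at C4 of the diene, largest LUMO coefficient at the ynoate β-carbon), placing OMe ortho to the lactone carbonyl and CH2OMe next to the heptamethylene chain, while the (3Z) geometry keeps CH2OMe on the outside of the s-cis diene.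

Step 9
Reactants: 20 (R)-4-benzyl-3-propanoyloxazolidin-2-one; 21 3-bromoprop-1-yne (propargyl bromide)
Product: 23 (R)-4-benzyl-3-[(S)-2-methylpent-4-ynoyl]oxazolidin-2-one, via sodium Z-enolate 22 (not isolated)
Conditions: NaN(SiMe3)2, THF, −78 °C; then 21, −78 to −40 °C
Reagents that add atoms: none
Why: Evans asymmetric alkylation, in which the chelated sodium Z-enolate 22 is alkylated by SN2 displacement on the face opposite the benzyl group of the (R)-auxiliary, setting the new α-stereocentre as (S).

Step 10
Reactants: 23 (R)-4-benzyl-3-[(S)-2-methylpent-4-ynoyl]oxazolidin-2-one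
Product: 24 (S)-2-methylpent-4-yn-1-ol
Conditions: LiBH4, H2O (1.1 equiv), Et2O, 0 °C; aqueous work-up
Reagents that add atoms: none
Why: Reductive cleavage of the N-acyl oxazolidinone by LiBH4 attacks the exocyclic carbonyl, releases the auxiliary and gives the primary alcohol without touching the α-stereocentre or the alkyne.

Step 11
Reactants: 24 (S)-2-methylpent-4-yn-1-ol
Product: 26 (S)-3,5-dimethyl-2,3-dihydrofuran, via (S)-4-methyl-2-methylideneoxolane 25 (not isolated)
Conditions: NaNH2 (10 mol%), neat, 120–140 °C, product distilled as it forms
Reagents that add atoms: none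
Why: Base-catalysed 5-exo-dig hydroalkoxylation of the alkynol gives the exocyclic enol ether 25, which isomerises under the same conditions to the more stable endocyclic enol ether, and the methyl-bearing stereocentre is not acidic enough to epimerise.

Step 12
Reactants: 19 methoxymethyl phenol macrolide; 26 (S)-3,5-dimethyl-2,3-dihydrofuran
Product: 28 lasiodiplactone A, via o-quinone methide 27 (not isolated)
Conditions: 26 (5 equiv), toluene, sealed tube, 170 °C
Reagents that add atoms: none
Why: Thermal 1,4-elimination of methanol from the o-hydroxybenzyl methyl ether gives o-quinone methide 27, which the enol ether traps in an inverse-electron-demand oxa-Diels–Alder reaction (β-carbon of 26 to the methide carbon, oxygen-bearing carbon to the quinone oxygen), suprafacial addition making the ketal cis-fused and approach anti to the C3 methyl group of 26 setting the ring-fusion CH and the ketal carbon.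

**Compound list**
1 | oct-1-yne | C#CCCCCCC | starting material
2 | (R)-2-methyloxirane ((R)-propylene oxide) | C[C@@H]1CO1 | starting material
3 | lithium oct-1-yn-1-ide | [Li]C#CCCCCCC | intermediate
4 | (R)-undec-4-yn-2-ol | C[C@@H](O)CC#CCCCCCC | intermediate
5 | (R)-undec-10-yn-2-ol | C[C@@H](O)CCCCCCCC#C | intermediate
6 | dilithium alkoxide acetylide of 5 | C[C@@H](O[Li])CCCCCCCC#C[Li] | intermediate
7 | (R)-11-hydroxydodec-2-ynoic acid | C[C@@H](O)CCCCCCCC#CC(=O)O | intermediate
8 | (R)-11-hydroxydodec-2-ynoic 2,4,6-trichlorobenzoic anhydride | C[C@@H](O)CCCCCCCC#CC(=O)OC(=O)c1c(Cl)cc(Cl)cc1Cl | intermediate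
9 | (R)-12-methyloxacyclododec-3-yn-2-one (ynolide) | C[C@@H]1CCCCCCCC#CC(=O)O1 | intermediate
10 | 3-methoxypropanoyl chloride | COCCC(=O)Cl | starting material
11 | 1,1-dichloroethene | C=C(Cl)Cl | starting material
12 | 1,1,1-trichloro-5-methoxypentan-3-one | COCCC(=O)CC(Cl)(Cl)Cl | intermediate
13 | 1,1-dichloro-5-methoxypent-1-en-3-one | COCCC(=O)C=C(Cl)Cl | intermediate
14 | 1-chloro-1,5-dimethoxypent-1-en-3-one | COCCC(=O)C=C(Cl)OC | intermediate
15 | 1,1,5-trimethoxypent-1-en-3-one | COCCC(=O)C=C(OC)OC | intermediate
16 | (3Z)-1,1,5-trimethoxy-3-(trimethylsilyloxy)penta-1,3-diene | COC(OC)=C/C(O[Si](C)(C)C)=C/COC | intermediate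
17 | cycloadduct: 12-membered (R)-lactone fused at its former alkyne carbons to a 3,3-dimethoxy-6-(methoxymethyl)-5-(trimethylsilyloxy)cyclohexa-1,4-diene (mixture at the CH(CH2OMe) carbon) | COCC1C(O[Si](C)(C)C)=CC(OC)(OC)C2=C1CCCCCCC[C@@H](C)OC2=O | intermediate
18 | trimethylsilyl ether of phenol 19 | COc1cc(O[Si](C)(C)C)c(COC)c2c1C(=O)O[C@H](C)CCCCCCC2 | intermediate
19 | methoxymethyl phenol macrolide: benzo-fused 12-membered (R)-lactone with OMe ortho and OH para to the lactone carbonyl and CH2OMe between OH and the chain | COc1cc(O)c(COC)c2c1C(=O)O[C@H](C)CCCCCCC2 | intermediate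
20 | (R)-4-benzyl-3-propanoyloxazolidin-2-one | CCC(=O)N1[C@H](Cc2ccccc2)COC1=O | starting material
21 | 3-bromoprop-1-yne (propargyl bromide) | C#CCBr | starting material
22 | sodium (Z)-enolate of 20 | C/C=C(\[O-])N1[C@H](Cc2ccccc2)COC1=O.[Na+] | intermediate
23 | (R)-4-benzyl-3-[(S)-2-methylpent-4-ynoyl]oxazolidin-2-one | C#CC[C@H](C)C(=O)N1[C@H](Cc2ccccc2)COC1=O | intermediate
24 | (S)-2-methylpent-4-yn-1-ol | C#CC[C@H](C)CO | intermediate
25 | (S)-4-methyl-2-methylideneoxolane | C=C1C[C@H](C)CO1 | intermediate
26 | (S)-3,5-dimethyl-2,3-dihydrofuran | CC1=C[C@H](C)CO1 | intermediate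
27 | o-quinone methide of 19 (methanol lost; exocyclic CH2 next to the ring C=O) | COC1=CC(=O)C(=C)C2=C1C(=O)O[C@H](C)CCCCCCC2 | intermediate
28 | lasiodiplactone A | COc1cc2c(c3c1C(=O)O[C@H](C)CCCCCCC3)C[C@H]1[C@H](C)CO[C@@]1(C)O2 | target

**Count**
Total: 12 steps. Longest linear sequence: 6 steps (1, 2, 3, 4, 8, 12).

**Steps most likely to fail**

Step 8. Cycloaddition between the terminally substituted diene and the β-alkyl ynoate may be slower than thermal decay of 16 (desilylation, loss of methanol, oligomerisation), or a (3E) portion of 16 may stay unreacted. Fallback, setting out from 9 and 11 and coming back at 27: the benzylic carbon is taken off the diene and added afterwards. Acetyl chloride is added to 11 (AlCl3, then Et3N) to give 4,4-dichlorobut-3-en-2-one F1. NaOMe in MeOH converts it into 4,4-dimethoxybut-3-en-2-one F2, and TMSOTf/Et3N gives 1,1-dimethoxy-3-(trimethylsilyloxy)buta-1,3-diene F3, the unhindered parent of 16. Heating F3 with 9 and acidic work-up should give the phenol without the methoxymethyl group, (R)-lasiodiplodin F4. Mannich aminomethylation (aq CH2O, Me2NH, EtOH) is expected at the ring position ortho to OH and para to OMe, next to the chain, giving the benzylic dimethylamine F5. MeI gives the trimethylammonium iodide F6, which on warming with 26 in toluene (80–110 °C) should lose trimethylamine hydroiodide to form 27 and from it 28.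

Step 4. Intermolecular acylation (diolide and oligomers) or conjugate addition of DMAP to the activated ynoate may outrun closure of the ring. Fallback, setting out from 1 and coming back at 9: the alcohol is activated instead of the acid. Steps 1 to 3 are run with purchased (S)-propylene oxide to give (S)-undec-4-yn-2-ol F7, (S)-undec-10-yn-2-ol F8 and (S)-11-hydroxydodec-2-ynoic acid F9. Mitsunobu macrolactonisation of F9 (PPh3, diisopropyl azodicarboxylate, toluene, high dilution, 0 °C to rt) closes the ring by SN2 attack of the acidic ynoate on the oxyphosphonium ion with inversion, which should give (R)-9.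

Step 12. Methanol loss from 19 may need temperatures at which 26 is consumed by addition of the phenol O–H or by oligomerisation, and facial discrimination falls as the temperature rises. Fallback, setting out from 19 and coming back at 27: the leaving group is exchanged for one that departs at low temperature. 19 is heated with neat morpholine (150 °C), which traps 27 as the Mannich base F10. MeI gives the N-methylmorpholinium iodide F11, and warming F11 with 26 in toluene at 80 °C should regenerate 27 under conditions that 26 tolerates, leading to 28.

**Further compounds**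
F1 | step 8 | 4,4-dichlorobut-3-en-2-one | CC(=O)C=C(Cl)Cl
F2 | step 8 | 4,4-dimethoxybut-3-en-2-one | CC(=O)C=C(OC)OC
F3 | step 8 | 1,1-dimethoxy-3-(trimethylsilyloxy)buta-1,3-diene | COC(OC)=CC(=C)O[Si](C)(C)C
F4 | step 8 | (R)-lasiodiplodin (19 without the CH2OMe group) | COc1cc(O)cc2c1C(=O)O[C@H](C)CCCCCCC2
F5 | step 8 | dimethylaminomethyl phenol macrolide (Mannich base) | COc1cc(O)c(CN(C)C)c2c1C(=O)O[C@H](C)CCCCCCC2
F6 | step 8 | trimethylammonium iodide of F5 | COc1cc(O)c(C[N+](C)(C)C)c2c1C(=O)O[C@H](C)CCCCCCC2.[I-]
F7 | step 4 | (S)-undec-4-yn-2-ol | C[C@H](O)CC#CCCCCCC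
F8 | step 4 | (S)-undec-10-yn-2-ol | C[C@H](O)CCCCCCCC#C
F9 | step 4 | (S)-11-hydroxydodec-2-ynoic acid | C[C@H](O)CCCCCCCC#CC(=O)O
F10 | step 12 | morpholinomethyl phenol macrolide (Mannich base) | COc1cc(O)c(CN3CCOCC3)c2c1C(=O)O[C@H](C)CCCCCCC2
F11 | step 12 | N-methylmorpholinium iodide of F10 | COc1cc(O)c(C[N+]3(C)CCOCC3)c2c1C(=O)O[C@H](C)CCCCCCC2.[I-]
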